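## Retrosynthetic overview

1. Ring A is closed last through the C4–C5 bond: an intramolecular Nozaki–Hiyama–Kishi addition of a 2-bromoalkene to the ring B ketone gives the tertiary C5–OH and the exocyclic methylene in one step.
2. The C7 trienyl side chain comes from a catalyst-controlled Rh/BINAP 1,4-addition of a trienylzirconocene to a ring B cyclohexenone.
3. Ring B, the C1–Br centre and the quaternary C10 come from an enantioselective bromonium-triggered semipinacol ring expansion of an achiral 1-[(Z)-alkenyl]cyclopentanol (cyclopentane to cyclohexanone).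
4. The cyclopentanol comes from a (Z)-enoate (Still–Gennari olefination of 4-bromopent-4-enal) and the di-Grignard reagent of 1,4-dibromobutane.
5. Ring order: temporary cyclopentane, then ring B by expansion, then ring A by closure.

Assumption: atom labels follow eudesmane numbering (C1 bears Br, C4 the methylidene, C5 the OH, C7 the side chain, C10 the methyl; the target is 1R,5R,7R,10R in these labels). The antipode of the acid catalyst in step 4 is taken as the one that gives (1R,10R), to be confirmed in the first run.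

## Route

Step 1
Reactants: 1 2,3-dibromoprop-1-ene; 2 (E)-N-tert-butylethanimine
Product: 5 4-bromopent-4-enal, via lithium aza-enolate 3 (not isolated), via alkylated imine 4 (not isolated)
Conditions: LiN(iPr)2, THF, −78 °C; then 1, −78 → 0 °C; then aq oxalic acid, Et2O, rt
Reagents that add atoms: water, O
Why: Metalloenamine alkylation of the acetaldimine aza-enolate at the allylic bromide of 1, followed by imine hydrolysis, gives the aldehyde; no stereocentre is formed.

Step 2
Reactants: 5 4-bromopent-4-enal
Product: 6 methyl (2Z)-6-bromo-2-methylhepta-2,6-dienoate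
Conditions: (CF3CH2O)2P(O)CH(CH3)CO2CH3, KN(SiMe3)2, 18-crown-6, THF, −78 °C
Reagents that add atoms: methyl 2-[bis(2,2,2-trifluoroethoxy)phosphoryl]propanoate, COC(=O)C(C)P(=O)(OCC(F)(F)F)OCC(F)(F)F
Why: Still–Gennari variant of the Horner–Wadsworth–Emmons olefination gives the kinetic (Z)-2-methyl enoate (ester cis to the chain), the geometry that step 4 turns into the correct C1/C10 relationship.

Step 3
Reactants: 6 methyl (2Z)-6-bromo-2-methylhepta-2,6-dienoate; 7 1,4-dibromobutane
Product: 9 1-[(2Z)-6-bromohepta-2,6-dien-2-yl]cyclopentan-1-ol, via di-Grignard reagent 8 (not isolated)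
Conditions: 7, Mg, THF, 35 °C, solution cannulated off excess Mg; then 6, THF, 0 °C → rt; aq NH4Cl
Reagents that add atoms: none
Why: Double Grignard addition to the ester (intermolecular 1,2-addition, then 5-exo closure onto the ketone) builds the achiral tertiary allylic cyclopentanol without touching the alkene geometry or the 2-bromoalkene.

Step 4
Reactants: 9 1-[(2Z)-6-bromohepta-2,6-dien-2-yl]cyclopentan-1-ol
Product: 10 (2R)-2-[(1R)-1,4-dibromopent-4-en-1-yl]-2-methylcyclohexan-1-one
Conditions: NBS (1.1 equiv), (R)-TRIP [(R)-3,3'-bis(2,4,6-triisopropylphenyl)-1,1'-binaphthyl-2,2'-diyl hydrogen phosphate] (10 mol %), 4 Å MS, toluene/CH2Cl2 4:1, −60 °C, dark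
Reagents that add atoms: N-bromosuccinimide, O=C1CCC(=O)N1Br
Why: Proposed new method: the bifunctional chiral phosphoric acid hydrogen-bonds the tertiary OH through P=O and activates NBS through P–OH, so Br+ is delivered to one enantiotopic face of the electron-rich trisubstituted (Z)-alkene (the 2-bromoalkene is deactivated); the bromiranium ion opens at tertiary C10 with concerted antiperiplanar 1,2-shift of a ring CH2 of the achiral cyclopentanol (the two CH2 groups lie on opposite alkene faces, so face selection alone decides the outcome), expanding the five-membered ring to the ring B cyclohexanone, and anti addition of Br and C9 across the Z-alkene gives the (1R,10R) pair directly; the closest known reaction types are the organocatalytic enantioselective halogenation/semipinacol ring expansion of strained 1-alkenylcyclobutanols and the racemic NBS-induced semipinacol shift of tertiary allylic alcohols, and to my knowledge neither has been shown enantioselectively for an unstrained cyclopentanol carrying a purely aliphatic alkene.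

Step 5
Reactants: 10 (2R)-2-[(1R)-1,4-dibromopent-4-en-1-yl]-2-methylcyclohexan-1-one
Product: 11 (6R)-6-[(1R)-1,4-dibromopent-4-en-1-yl]-6-methylcyclohex-2-en-1-one
Conditions: IBX (2-iodoxybenzoic acid, 2.0 equiv), DMSO/toluene 1:2, 70 °C
Reagents that add atoms: none
Why: IBX-mediated α,β-dehydrogenation proceeds through the only possible enol (C10 is quaternary), so the enone forms regiospecifically at C6=C7 and both stereocentres are untouched.

Step 6
Reactants: 12 2-methylbut-1-en-3-yne
Product: 14 (1E)-1-iodo-3-methylbuta-1,3-diene, via dienylzirconocene chloride 13 (not isolated)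
Conditions: Cp2Zr(H)Cl (1.1 equiv), CH2Cl2, rt; then I2 (1.05 equiv), 0 °C
Reagents that add atoms: iodine, II
Why: syn-Hydrozirconation of the terminal alkyne places Zr at the terminus and iodinolysis with retention gives the (E)-dienyl iodide.

Step 7
Reactants: 14 (1E)-1-iodo-3-methylbuta-1,3-diene; 15 propyne
Product: 16 (4E)-6-methylhepta-4,6-dien-2-yne
Conditions: 15 (excess, condensed), Pd(PPh3)2Cl2 (3 mol %), CuI (6 mol %), Et3N, THF, 0 °C → rt, sealed tube
Reagents that add atoms: none
Why: Sonogashira coupling of the alkenyl iodide with the terminal alkyne proceeds with retention of the E geometry.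

Step 8
Reactants: 16 (4E)-6-methylhepta-4,6-dien-2-yne; 11 (6R)-6-[(1R)-1,4-dibromopent-4-en-1-yl]-6-methylcyclohex-2-en-1-one
Product: 18 (2R,5R)-2-[(1R)-1,4-dibromopent-4-en-1-yl]-2-methyl-5-[(2E,4E)-6-methylhepta-2,4,6-trien-2-yl]cyclohexan-1-one, via trienylzirconocene chloride 17 (not isolated)
Conditions: 16 (1.6 equiv), Cp2Zr(H)Cl (1.5 equiv), THF, rt, 1 h; then 11, [Rh(cod)(MeCN)2]BF4 (5 mol %), (R)-BINAP (6 mol %), THF, rt; aq NH4Cl
Reagents that add atoms: none
Why: syn-Hydrozirconation of the 2-alkyne puts Zr on the methyl-bearing carbon (fixing the 2E geometry), and Hayashi-type Rh/BINAP asymmetric 1,4-addition of the alkenylzirconocene to the enone sets C7 under catalyst control ((R)-BINAP is the antipode that gives (R)-3-substituted cyclohexanones from cyclohexenone in this reaction class), the remote C10 centre exerting little bias.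

Step 9
Reactants: 18 (2R,5R)-2-[(1R)-1,4-dibromopent-4-en-1-yl]-2-methyl-5-[(2E,4E)-6-methylhepta-2,4,6-trien-2-yl]cyclohexan-1-one
Product: 19 (1R,4aR,6R,8aR)-1-bromo-8a-methyl-4-methylidene-6-[(2E,4E)-6-methylhepta-2,4,6-trien-2-yl]decahydronaphthalen-4a-ol
Conditions: CrCl2 (6 equiv), NiCl2 (2 mol %), degassed DMF, rt → 40 °C; pH 7 buffer work-up
Reagents that add atoms: none
Why: Intramolecular Nozaki–Hiyama–Kishi reaction (zerovalent nickel inserts into the alkenyl C–Br bond, transmetalation gives an alkenyl species of trivalent chromium that adds to the ketone; the secondary alkyl bromide is inert to CrCl2); the equatorial C7 side chain locks ring B with axial C10-methyl and equatorial bromoalkyl arm, and chair-like closure with equatorial C4–C5 bond formation and equatorial Br gives the trans-fused 5α-alcohol (4aR).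

## Compound list

1 | 2,3-dibromoprop-1-ene | C=C(Br)CBr | starting material
2 | (E)-N-tert-butylethanimine (acetaldehyde N-tert-butylimine) | C/C=N/C(C)(C)C | starting material
3 | lithium aza-enolate of 2 (lithium N-tert-butyl-N-ethenylamide, formed in the flask) | [Li]N(C=C)C(C)(C)C | intermediate
4 | (E)-N-tert-butyl-4-bromopent-4-en-1-imine (formed in the flask) | C=C(Br)CC/C=N/C(C)(C)C | intermediate
5 | 4-bromopent-4-enal | C=C(Br)CCC=O | intermediate
6 | methyl (2Z)-6-bromo-2-methylhepta-2,6-dienoate | COC(=O)/C(C)=C\CCC(Br)=C | intermediate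
7 | 1,4-dibromobutane | BrCCCCBr | starting material
8 | butane-1,4-diylbis(magnesium bromide) (formed in the flask) | Br[Mg]CCCC[Mg]Br | intermediate
9 | 1-[(2Z)-6-bromohepta-2,6-dien-2-yl]cyclopentan-1-ol (carbinol carbon cis to the CH2 chain) | OC1(CCCC1)/C(C)=C\CCC(Br)=C | intermediate
10 | (2R)-2-[(1R)-1,4-dibromopent-4-en-1-yl]-2-methylcyclohexan-1-one | O=C1CCCC[C@@]1(C)[C@H](Br)CCC(Br)=C | intermediate
11 | (6R)-6-[(1R)-1,4-dibromopent-4-en-1-yl]-6-methylcyclohex-2-en-1-one | O=C1C=CCC[C@@]1(C)[C@H](Br)CCC(Br)=C | intermediate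
12 | 2-methylbut-1-en-3-yne | C=C(C)C#C | starting material
13 | chloridobis(cyclopentadienyl)[(1E)-3-methylbuta-1,3-dien-1-yl]zirconium (formed in the flask) | C=C(C)/C=C/[Zr](Cl)(C1C=CC=C1)C1C=CC=C1 | intermediate
14 | (1E)-1-iodo-3-methylbuta-1,3-diene | C=C(C)/C=C/I | intermediate
15 | propyne | CC#C | starting material
16 | (4E)-6-methylhepta-4,6-dien-2-yne | CC#C/C=C/C(C)=C | intermediate
17 | chloridobis(cyclopentadienyl)[(2E,4E)-6-methylhepta-2,4,6-trien-2-yl]zirconium (formed in the flask) | C=C(C)/C=C/C=C(\C)[Zr](Cl)(C1C=CC=C1)C1C=CC=C1 | intermediate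
18 | (2R,5R)-2-[(1R)-1,4-dibromopent-4-en-1-yl]-2-methyl-5-[(2E,4E)-6-methylhepta-2,4,6-trien-2-yl]cyclohexan-1-one | C=C(C)/C=C/C=C(\C)[C@@H]1CC[C@@](C)([C@H](Br)CCC(Br)=C)C(=O)C1 | intermediate
19 | (1R,4aR,6R,8aR)-1-bromo-8a-methyl-4-methylidene-6-[(2E,4E)-6-methylhepta-2,4,6-trien-2-yl]decahydronaphthalen-4a-ol (trans-fused; Br equatorial, OH axial, side chain equatorial, angular CH3 axial) | C=C(C)/C=C/C=C(\C)[C@@H]1CC[C@@]2(C)[C@H](Br)CCC(=C)[C@]2(O)C1 | target

## Step count and risks

Total step count: 9. Longest linear sequence: 7 (steps 1, 2, 3, 4, 5, 8, 9).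

**Step 4 (proposed new enantioselective ring expansion).** Possible failures are bromo-epoxide formation instead of migration, attack of the 2-bromoalkene on the cation, or low enantioselectivity.

Fallback, from 9 back to 18, using known chemistry: the rearrangement is run without a chiral catalyst (NBS, CH2Cl2/hexafluoroisopropanol, 0 °C; the halonium-induced semipinacol shift of tertiary allylic alcohols is an established racemic reaction). This gives 10 together with its enantiomer, (2S)-2-[(1S)-1,4-dibromopent-4-en-1-yl]-2-methylcyclohexan-1-one F1. The racemate is dehydrogenated as in step 5 to 11 plus (6S)-6-[(1S)-1,4-dibromopent-4-en-1-yl]-6-methylcyclohex-2-en-1-one F2. It is then put through step 8 unchanged: the (R)-BINAP rhodium catalyst sets C7 in the same absolute sense in both enantiomers, so 11 gives 18 and F2 gives the diastereomer (2S,5R)-2-[(1S)-1,4-dibromopent-4-en-1-yl]-2-methyl-5-[(2E,4E)-6-methylhepta-2,4,6-trien-2-yl]cyclohexan-1-one F3. F3 is removed by chromatography and the route is rejoined at 18 (at most 50 % from 9).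

**Step 8 (hydrozirconation and Rh-catalysed 1,4-addition).** Possible failures are imperfect regioselectivity in the hydrozirconation of the internal enyne, slow transfer of the α-branched alkenyl group, or incomplete catalyst control at C7.

Fallback, from 11 back to 19, with an alkyne as linchpin: catalyst-controlled Ni-catalysed conjugate addition of Me2AlC≡CSiMe3 (from ethynyltrimethylsilane, n-butyllithium and Me2AlCl; Ni(acac)2 with a chiral bis(oxazoline) ligand, Et2O, 0 °C) gives (2R,5R)-2-[(1R)-1,4-dibromopent-4-en-1-yl]-2-methyl-5-[(trimethylsilyl)ethynyl]cyclohexan-1-one F4, with C7 epimers separated if needed. K2CO3 in MeOH removes the silyl group to give (2R,5R)-2-[(1R)-1,4-dibromopent-4-en-1-yl]-5-ethynyl-2-methylcyclohexan-1-one F5. The CrCl2/NiCl2 conditions of step 9 close ring A to (1R,4aR,6R,8aR)-1-bromo-6-ethynyl-8a-methyl-4-methylidenedecahydronaphthalen-4a-ol F6. Zr-catalysed carboalumination (AlMe3, Cp2ZrCl2, CH2Cl2) followed in the same flask by Pd(PPh3)4/ZnCl2 coupling of the (E)-alkenylalane with dienyl iodide 14 then gives 19.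

**Step 9 (ring A closure).** Possible failures are sluggish insertion into the alkenyl bromide, competing cis-fused closure, or Grob fragmentation of the product alkoxide (the C5–O, C5–C10 and C1–Br bonds are antiperiplanar) if the medium turns basic.

Fallback, from 18 back to 19, with an organoboron in place of the organochromium: Miyaura borylation of the 2-bromoalkene (B2pin2, Pd(dppf)Cl2, KOPh, toluene, 50 °C; the neopentyl secondary bromide is not touched) gives (2R,5R)-2-[(1R)-1-bromo-4-(4,4,5,5-tetramethyl-1,3,2-dioxaborolan-2-yl)pent-4-en-1-yl]-2-methyl-5-[(2E,4E)-6-methylhepta-2,4,6-trien-2-yl]cyclohexan-1-one F7. [Rh(cod)(OH)]2-catalysed intramolecular 1,2-addition of the alkenylboronate to the ketone (dioxane/H2O, rt, no added base) then gives 19.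

## Further compounds

F1 | step 4 | (2S)-2-[(1S)-1,4-dibromopent-4-en-1-yl]-2-methylcyclohexan-1-one | O=C1CCCC[C@]1(C)[C@@H](Br)CCC(Br)=C
F2 | step 4 | (6S)-6-[(1S)-1,4-dibromopent-4-en-1-yl]-6-methylcyclohex-2-en-1-one | O=C1C=CCC[C@]1(C)[C@@H](Br)CCC(Br)=C
F3 | step 4 | (2S,5R)-2-[(1S)-1,4-dibromopent-4-en-1-yl]-2-methyl-5-[(2E,4E)-6-methylhepta-2,4,6-trien-2-yl]cyclohexan-1-one | C=C(C)/C=C/C=C(\C)[C@@H]1CC[C@](C)([C@@H](Br)CCC(Br)=C)C(=O)C1
F4 | step 8 | (2R,5R)-2-[(1R)-1,4-dibromopent-4-en-1-yl]-2-methyl-5-[(trimethylsilyl)ethynyl]cyclohexan-1-one | C[Si](C)(C)C#C[C@@H]1CC[C@@](C)([C@H](Br)CCC(Br)=C)C(=O)C1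
F5 | step 8 | (2R,5R)-2-[(1R)-1,4-dibromopent-4-en-1-yl]-5-ethynyl-2-methylcyclohexan-1-one | C#C[C@@H]1CC[C@@](C)([C@H](Br)CCC(Br)=C)C(=O)C1
F6 | step 8 | (1R,4aR,6R,8aR)-1-bromo-6-ethynyl-8a-methyl-4-methylidenedecahydronaphthalen-4a-ol | C#C[C@@H]1CC[C@@]2(C)[C@H](Br)CCC(=C)[C@]2(O)C1
F7 | step 9 | (2R,5R)-2-[(1R)-1-bromo-4-(4,4,5,5-tetramethyl-1,3,2-dioxaborolan-2-yl)pent-4-en-1-yl]-2-methyl-5-[(2E,4E)-6-methylhepta-2,4,6-trien-2-yl]cyclohexan-1-one | C=C(C)/C=C/C=C(\C)[C@@H]1CC[C@@](C)([C@H](Br)CCC(=C)B2OC(C)(C)C(C)(C)O2)C(=O)C1
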